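**Retrosynthetic overview**
- Both prenyl C–C bonds are traced back by a double retro-[3,3] shift to the two catechol oxygens. The precursor is 3',4'-bis-O-(1,1-dimethylallyl)orobol, in which each ether has only one free ortho carbon (C5' and C2').
- The key disconnection is the two tertiary allyl–O(aryl) bonds. Both are made in one operation on unprotected orobol with a 1,1-dimethylallyl carbonate, selecting two of four OH groups.
- Orobol comes from O1–C2 closure of ring C on a deoxybenzoin plus one carbon from DMF. The deoxybenzoin comes from phloroglucinol and 3,4-dihydroxyphenylacetic acid.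
- Rings A and B are bought. Ring C (the pyranone) is the only ring formed, in step 1.

Assumption: the SMILES has no stereocentre and no E/Z alkene (both alkenes end in CMe2), and the C3–C1' axis is not configurationally stable. The target is therefore achiral and no enantioselective step is needed.

**Step 1**
Reactants: 1 phloroglucinol; 2 3,4-dihydroxyphenylacetic acid
Product: 5 orobol (5,7,3',4'-tetrahydroxyisoflavone), via deoxybenzoin 3 (not isolated), via enaminone 4 (not isolated)
Conditions: BF3·OEt2 (solvent), 85 °C, 1.5 h; then DMF, MsCl (3 equiv), 0 → 70 °C, 2 h; ice-water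
Reagents that add atoms: N,N-dimethylformamide, CN(C)C=O
Why: BF3-promoted Friedel–Crafts (Hoesch-type) C-acylation of symmetrical phloroglucinol gives 3 with no regiochemical choice, the Vilsmeier-type iminium salt from DMF/MsCl formylates the activated methylene to 4, and the ortho-OH closes ring C by addition–elimination (O1–C2 bond, loss of Me2NH), the free catechol being tolerated because no base is present (deoxybenzoin route to isoflavones).

**Step 2**
Reactants: 6 2-methylbut-3-en-2-ol
Product: 8 tert-butyl (2-methylbut-3-en-2-yl) carbonate, via lithium alkoxide 7 (not isolated)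
Conditions: n-BuLi (1.05 equiv), THF, −78 → 0 °C; then Boc2O (1.05 equiv), 0 °C → rt; H2O work-up
Reagents that add atoms: di-tert-butyl dicarbonate (Boc2O), CC(C)(C)OC(=O)OC(=O)OC(C)(C)C
Why: Alkoxide acylation, in which the hindered tertiary alcohol is first made into its lithium alkoxide and then attacks Boc2O cleanly at the carbonyl, so the mixed carbonate forms without allylic transposition.

**Step 3**
Reactants: 5 orobol; 8 tert-butyl (2-methylbut-3-en-2-yl) carbonate (2.1 equiv)
Product: 11 3',4'-bis-O-(1,1-dimethylallyl)orobol, via dipotassium salt 9 (not isolated), via mono-ether 10 (not isolated)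
Conditions: KOtBu (2.0 equiv), degassed DMF, 0 °C, Ar; then Pd(PPh3)4 (5 mol %), 8 added slowly in THF, 0 °C, 2 h; AcOH (2 equiv); short Et3N-washed silica plug
Reagents that add atoms: none
Why: Proposed new method: a protecting-group-free, charge-gated double Tsuji–Trost O-(1,1-dimethylallyl)ation in which two equivalents of KOtBu turn 5 into dianion 9, so that the weakly nucleophilic vinylogous-carboxylate 7-phenoxide (pKa about 7) and the more basic ring B catecholate (pKa about 9–10) compete at equal concentration for the cationic (1,1-dimethylallyl)palladium complex made from 8 and zerovalent palladium, the ring B oxygen attacking the more substituted allyl terminus under kinetic control at 0 °C, the tert-butoxide released from each molecule of 8 unmasking the second catechol oxygen for the second C–O bond, any 7-O-ether formed by mistake being a vinylogous allyl ester that zerovalent palladium re-ionises and passes on while the ring B ethers (poor leaving groups) persist, and the chelated 5-OH staying silent; the closest known reactions are the Pd(PPh3)4-catalysed reverse prenylation of catechols with tertiary allyl carbonates and the dianion-controlled ring B O-alkylation of 7,4'-dihydroxyisoflavones, which have not been combined on a free tetrahydroxyisoflavone.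

**Step 4**
Reactants: 11 3',4'-bis-O-(1,1-dimethylallyl)orobol
Product: 13 5,7,3',4'-tetrahydroxy-2',5'-diprenylisoflavone (target), via mono-rearranged phenol 12 (not isolated)
Conditions: PhNEt2, 130 °C, 3 h, Ar
Reagents that add atoms: none
Why: Double aromatic Claisen rearrangement, in which each ether has a single ortho C–H to migrate to (O4'→C5' first, then O3'→C2'), the [3,3] allyl inversion turns the tertiary ether into the linear prenyl group, tautomerisation to the phenol makes each shift irreversible, the gem-dimethyl group lowers the barrier so that 130 °C suffices, the weakly basic solvent suppresses acid-induced isoprene loss and chroman formation, and no stereocentre is created.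

**Compound list**
1 | phloroglucinol (benzene-1,3,5-triol) | Oc1cc(O)cc(O)c1 | starting material
2 | 3,4-dihydroxyphenylacetic acid | OC(=O)Cc1ccc(O)c(O)c1 | starting material
3 | 2-(3,4-dihydroxyphenyl)-1-(2,4,6-trihydroxyphenyl)ethan-1-one (deoxybenzoin, not isolated) | O=C(Cc1ccc(O)c(O)c1)c1c(O)cc(O)cc1O | intermediate
4 | 2-(3,4-dihydroxyphenyl)-3-(dimethylamino)-1-(2,4,6-trihydroxyphenyl)prop-2-en-1-one (enaminone, alkene geometry not fixed, not isolated) | CN(C)C=C(c1ccc(O)c(O)c1)C(=O)c1c(O)cc(O)cc1O | intermediate
5 | orobol, 3-(3,4-dihydroxyphenyl)-5,7-dihydroxychromen-4-one | Oc1cc(O)c2c(c1)occ(-c1ccc(O)c(O)c1)c2=O | intermediate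
6 | 2-methylbut-3-en-2-ol | C=CC(C)(C)O | starting material
7 | lithium 2-methylbut-3-en-2-olate (not isolated) | [Li+].[O-]C(C)(C)C=C | intermediate
8 | tert-butyl (2-methylbut-3-en-2-yl) carbonate | C=CC(C)(C)OC(=O)OC(C)(C)C | intermediate
9 | orobol 7,4'-dipotassium salt (not isolated) | [K+].[K+].[O-]c1cc(O)c2c(c1)occ(-c1ccc([O-])c(O)c1)c2=O | intermediate
10 | 5,7-dihydroxy-3-[3-hydroxy-4-(2-methylbut-3-en-2-yloxy)phenyl]chromen-4-one (4'-O-mono-ether, drawn neutral, not isolated) | C=CC(C)(C)Oc1ccc(-c2coc3cc(O)cc(O)c3c2=O)cc1O | intermediate
11 | 5,7-dihydroxy-3-[3,4-bis(2-methylbut-3-en-2-yloxy)phenyl]chromen-4-one | C=CC(C)(C)Oc1ccc(-c2coc3cc(O)cc(O)c3c2=O)cc1OC(C)(C)C=C | intermediate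
12 | 5,7-dihydroxy-3-[4-hydroxy-3-(2-methylbut-3-en-2-yloxy)-5-(3-methylbut-2-enyl)phenyl]chromen-4-one (not isolated) | CC(C)=CCc1cc(-c2coc3cc(O)cc(O)c3c2=O)cc(OC(C)(C)C=C)c1O | intermediate
13 | 3-[3,4-dihydroxy-2,5-bis(3-methylbut-2-enyl)phenyl]-5,7-dihydroxychromen-4-one (achiral) | CC(C)=CCc1cc(-c2coc3cc(O)cc(O)c3c2=O)c(CC=C(C)C)c(O)c1O | target

**Total step count:** 4. **Longest linear sequence:** 3 (steps 1, 3, 4).

**Steps most likely to fail**

Step 3 (the new step).
- Risks: competing O7- or C6/C8-allylation of ring A, branched-to-linear ether isomerisation, and air oxidation or palladium chelation by the catecholate.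
- The fallback uses known chemistry only. It sets out from 5 and comes back at 11.
- The most acidic 7-OH of 5 is silylated (TIPSCl 1.0 equiv, imidazole, DMF, 0 °C) to give 7-O-triisopropylsilylorobol F1.
- The free catechol then undergoes the established neutral double reverse prenylation (Pd(PPh3)4 5 mol %, 8 2.5 equiv, THF, 0 °C). This runs through the silylated 4'-O-mono-ether F2 to the silylated bis-ether F3.
- Bu4NF buffered with AcOH (THF, 0 °C) removes the silyl group without touching the tertiary ethers and delivers 11.

Step 4.
- Risks: loss of isoprene from the crowded vicinal bis-ether, ipso-Claisen followed by intramolecular Diels–Alder capture by the neighbouring vinyl ether (cage formation), and slow migration into the hindered C2'.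
- The fallback installs one prenyl group at a time. It sets out from 5 and comes back at 13.
- Under the step 3 conditions with only 1.0 equiv of 8, compound 5 gives mono-ether 10, which is now isolated. Heating it (PhNEt2, 120 °C) gives 5'-prenylorobol F4.
- A second O-alkylation with 1.0 equiv of 8 goes to the less hindered 3'-oxygen, because the 4'-oxygen is now flanked by the prenyl group. This gives 12, now isolated.
- The Claisen rearrangement of 12 into C2' gives 13. No intermediate carries two neighbouring tertiary ethers, so there is no tethered dienophile and less steric strain.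

Step 1.
- Risks: the free catechol chelates BF3, which can lower conversion in the acylation or the ring closure and complicate isolation.
- The fallback carries the catechol as its dimethyl ether. It sets out from 1 and comes back at 5.
- Compound 1 is acylated with commercial 3,4-dimethoxyphenylacetic acid (BF3·OEt2, 85 °C) to give the dimethoxy deoxybenzoin F5, which is isolated.
- DMF/MsCl/BF3·OEt2 converts F5 through the dimethoxy enaminone F6 into 5,7-dihydroxy-3',4'-dimethoxyisoflavone F7.
- BBr3 (CH2Cl2, −78 °C → rt) cleaves both methyl ethers to give 5.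

**Further compounds**
F1 | step 3 | 7-O-triisopropylsilylorobol | CC(C)[Si](Oc1cc(O)c2c(c1)occ(-c1ccc(O)c(O)c1)c2=O)(C(C)C)C(C)C
F2 | step 3 | 7-O-triisopropylsilyl-4'-O-(1,1-dimethylallyl)orobol | C=CC(C)(C)Oc1ccc(-c2coc3cc(O[Si](C(C)C)(C(C)C)C(C)C)cc(O)c3c2=O)cc1O
F3 | step 3 | 7-O-triisopropylsilyl-3',4'-bis-O-(1,1-dimethylallyl)orobol | C=CC(C)(C)Oc1ccc(-c2coc3cc(O[Si](C(C)C)(C(C)C)C(C)C)cc(O)c3c2=O)cc1OC(C)(C)C=C
F4 | step 4 | 5'-prenylorobol (5,7,3',4'-tetrahydroxy-5'-prenylisoflavone) | CC(C)=CCc1cc(-c2coc3cc(O)cc(O)c3c2=O)cc(O)c1O
F5 | step 1 | 2-(3,4-dimethoxyphenyl)-1-(2,4,6-trihydroxyphenyl)ethan-1-one | COc1ccc(CC(=O)c2c(O)cc(O)cc2O)cc1OC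
F6 | step 1 | 2-(3,4-dimethoxyphenyl)-3-(dimethylamino)-1-(2,4,6-trihydroxyphenyl)prop-2-en-1-one | COc1ccc(C(=CN(C)C)C(=O)c2c(O)cc(O)cc2O)cc1OC
F7 | step 1 | 5,7-dihydroxy-3',4'-dimethoxyisoflavone | COc1ccc(-c2coc3cc(O)cc(O)c3c2=O)cc1OC
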